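## The problem

Neocryptomerin (20) is two flavones joined by one oxygen atom, which links C4' of ring B of flavone 1 to C6 of ring A of flavone 2. On the flavone 2 side this oxygen sits between the oxygens on C5 and C7, so the diaryl ether is crowded and is best made while that ring is still a simple phenol. There is no stereocentre; the whole difficulty is regiochemical. Of the five phenolic oxygens only O7 of flavone 1 is methylated, and late methylation could not tell it from the 7-hydroxyl and 4'-hydroxyl of flavone 2. The groups on flavone 2 must therefore be protected so that they come off without touching a non-chelated aryl methyl ether, which excludes methyl ethers there. Both chromones can open at C2 under hot hydroxide, and 1,3-polycarbonyl intermediates can fold by aldol as well as by Claisen condensation. The enabling feature is ring A of flavone 1 (ring A1): C5, C7 and C8a carry oxygen, C4a carries the C4 carbonyl, and the methoxyl on C7 lies midway between the equivalent oxygens on C5 and C8a. That is the pattern produced when a 4-methoxy-2-pyranone is opened and its carbonyl carbon is joined to a chain carbon that becomes C4a.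

## Retrosynthesis

**20 to 19.** The three O-benzyl bonds on flavone 2 are cut last. Benzyl is chosen over methyl or isopropyl because BCl3 with a cation scavenger removes it at low temperature, where the 7-methoxyl of flavone 1 is inert. The forward step only has to distinguish benzyl from methyl ethers.

**19 to 18.** The O1–C2 bond of ring C of flavone 1 is cut, giving the ortho-hydroxyaryl 1,3-diketone 18. A cross-coupling cut at C2–C1' would leave the methoxyl placement unsolved. In 18 the two phenols flanking the acyl group are equivalent, so acid cyclodehydration can give only one chromone, with the 5-hydroxyl and 7-methoxyl already placed.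

**18 to 16 (key disconnection).** The C4a–C5 bond of ring A1 is cut and the ring is unfolded to the pyranone 16 via the ring-opened ester 17. Acylating a ready-made monomethylated phloroglucinol would face two non-equivalent ring positions and would need a Lewis acid in the presence of benzyl ethers. Cutting through the ring replaces this with the folding of a chain in which the methoxyl already sits on the right carbon. A whole benzene ring is exchanged for a commercial pyranone and a four-carbon diketone chain. The forward reaction must fold by Claisen and not by aldol condensation.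

**16 to 15 and 12.** The bond between the aroyl carbon and the terminal chain carbon is cut. This is the convergent cut: a nine-carbon pyranone ketone (15) and the complete flavone 2 as its methyl benzoate (12). Cuts further inside the chain would need enolizable acyl donors. The forward step needs the dianion of 15 to react only at its terminal carbon, and the ester of 12 to be the acceptor and not the chromone.

**15 to 13 and 14.** The bond between the pyranone methylene and the acetyl carbon is cut. The 6-methyl group of 13 is a vinylogous ester α-position and can be lithiated. Weinreb amide 14 is used so that the product ketone is released only on work-up.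

**12 to 9, 10 and carbon monoxide.** Ring C of flavone 2 is cut at C4–C4a, C3–C4 and O1–C2, giving iodophenol 9, alkyne 10 and CO. The classical chalcone route was set aside for two reasons:
- It needs an ortho-hydroxyacetophenone made by Lewis-acid acylation, which endangers the benzyl ethers.
- It needs hydroxide, which would saponify the ester reserved for the union with 15.

The forward annulation has to give 6-endo closure to the flavone rather than 5-exo closure to an aurone.

**9 to 8 to 6.** The C–I bond is cut, then the phenol oxygen is traced to the formyl carbon of aldehyde 6 through aryl formate 7 (Baeyer–Villiger). Phenol 8 is symmetric, so iodination ortho to the hydroxyl has only one outcome. After annulation this gives the 5,6,7-trioxygenated pattern with the aryloxy group on C6.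

**6 to 4 and 5.** The diaryl ether is cut on the benzoate side, where the ester activates fluoride displacement (SNAr). Cutting on the other side would need an electrophilic trioxygenated arene. Phenol 4 has a single free hydroxyl, so the forward step has no regiochemical question, only the reactivity of a hindered, weakly nucleophilic phenoxide.

**4 to 3 to 2 to 1.** The three hydroxyls of 1 are told apart by acidity. The hydroxyl para to the aldehyde is allylated first (2), the other two are benzylated (3), and the allyl group is removed (4). This costs three steps but each is a standard operation on a cheap starting material.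

## Roads not taken

**Alternative 1:** Ring A of flavone 2 would be cut across C7–C8 and C4a–C8a. The product of the key step would be phenol A1, formed by heating cyclobutenone A2 with silyloxyacetylene A3 in a Danheiser benzannulation (ring opening to a vinylketene, [2+2] addition, second ring opening, 6π electrocyclization, tautomerization).
- Merits: the aryloxy group is placed on an sp3 carbon before the arene exists, so the crowded C6–O bond is never made by substitution with a hindered phenoxide. The four ring oxygens emerge fully differentiated, and the ynol ether polarity fixes the regiochemistry. On the diaryl ether bond this road is better than the chosen one.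
- Weak points: A2 is not a catalogue compound, needs several steps, and has an acidic, eliminable hydrogen next to the ketone. A3 is moisture-sensitive. The differentiation of O5 and O7 is wasted, because both end as free hydroxyls. The two ring CH positions of A1 are no longer equivalent, so the later acylation at C4a meets a regiochemical problem that symmetric phenol 8 does not have.
- Comparison: it spends its key step on a ring available from a gallate and leaves the single methyl ether unaddressed. The chosen plan accepts a three-step hydroxyl differentiation and a forcing SNAr, and in return its key step settles the one real selectivity problem.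

**Alternative 2:** Ring C of flavone 2 would be cut at C4–C4a and O1–C2. Symmetric phenol A5 and β-ketoester A6 would condense on strong heating, through an aroylketene, to give flavone ester A4 in one operation.
- Merits: one step from phenol to flavone, with no iodination, palladium or carbon monoxide, where the chosen plan uses two steps (6 and 7). The symmetry of A5 removes any regiochemical question. On step economy for this ring it is better.
- Weak points: the thermal condensation is reliable mainly for polyhydroxy phenols that can react as keto tautomers. A monophenol with two ortho-alkoxy neighbours is a poorer partner, and 4-arylcoumarin formation competes. The methyl benzoate can transesterify with the phenol at the temperatures needed. Isopropyl ethers are needed for thermal stability.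
- Comparison: it says nothing about ring A1. The same condensation on the flavone 1 side would face a phenol with two non-equivalent acylation sites, which is the ambiguity the pyranone folding removes. The chosen plan sets mild conditions that spare benzyl ethers and the ester against the extra step.

**Alternative 3:** Ring B of flavone 1 would be cut across C2'–C3' and C4'–C5'. Methyl coumalate A8 and aryl ethynyl ether A9 would undergo [4+2] cycloaddition and lose CO2, giving the 4-aryloxybenzoate A7.
- Merits: the regiochemistry is fixed by the polarity of both partners. The hindered phenoxide only has to attack a small two-carbon electrophile when the ynol ether is made, so a hot SNAr on a deactivated phenoxide is avoided. The oxygen para to the aryloxy group is present from the start, so no Baeyer–Villiger step on an aryloxy-substituted aldehyde is needed. In these two respects it is gentler than the chosen plan.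
- Weak points: ring B of flavone 1 is the simplest ring of the target and is available as fluoride 5. A9 needs the same hydroxyl differentiation as 4, plus a Dakin-type oxidation, a silylation and a two-stage ynol ether synthesis with strong base.
- Comparison: A7 is only the silyl ether of phenol 8, reached by a longer path. The chosen plan makes 8 in two steps from 4 (steps 4 and 5) and leaves the key step for ring A1.

Key step: step 10

Assumption: the 1,3-dicarbonyl compounds 16, 17 and 18 are drawn and named as keto forms although they will exist largely as chelated enols; this changes no step.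

## Route

Step 1
Reactants: 1 3,4,5-trihydroxybenzaldehyde
Product: 2 3,5-dihydroxy-4-(prop-2-en-1-yloxy)benzaldehyde
Conditions: allyl bromide (1.05 equiv), KHCO3 (1.1 equiv), DMF, 25 °C, under N2
Reagents that add atoms: allyl bromide, C=CCBr
Why: The hydroxyl para to the formyl group is the most acidic, so a hydrogencarbonate base forms only that phenoxide and the Williamson etherification occurs there (selective para-O-alkylation of gallates).

Step 2
Reactants: 2 3,5-dihydroxy-4-(prop-2-en-1-yloxy)benzaldehyde
Product: 3 3,5-bis(benzyloxy)-4-(prop-2-en-1-yloxy)benzaldehyde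
Conditions: BnBr (2.4 equiv), K2CO3 (3 equiv), DMF, 50 °C
Reagents that add atoms: benzyl bromide, BrCc1ccccc1
Why: Williamson etherification of the two remaining, equivalent phenols; the temperature is far below that of an aromatic Claisen rearrangement of the allyl ether.

Step 3
Reactants: 3 3,5-bis(benzyloxy)-4-(prop-2-en-1-yloxy)benzaldehyde
Product: 4 3,5-bis(benzyloxy)-4-hydroxybenzaldehyde
Conditions: Pd(PPh3)4 (2 mol %), morpholine (5 equiv), THF, 25 °C
Reagents that add atoms: none
Why: Tsuji–Trost deallylation: zerovalent palladium ionizes the allyl aryl ether to the stabilized para-formyl phenoxide and a π-allyl complex that morpholine captures; benzyl ethers are untouched and any aminal of the aldehyde reverts on work-up.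

Step 4
Reactants: 4 3,5-bis(benzyloxy)-4-hydroxybenzaldehyde; 5 methyl 4-fluorobenzoate
Product: 6 methyl 4-[2,6-bis(benzyloxy)-4-formylphenoxy]benzoate
Conditions: 5 (1.5 equiv), Cs2CO3 (1.5 equiv), DMSO, 110 °C
Reagents that add atoms: none
Why: Nucleophilic aromatic substitution (SNAr) of the fluoride para to the ester by the caesium phenoxide; only one oxygen of 4 is free, so the crowded diaryl ether forms without a regiochemical question.

Step 5
Reactants: 6 methyl 4-[2,6-bis(benzyloxy)-4-formylphenoxy]benzoate
Product: 8 methyl 4-[2,6-bis(benzyloxy)-4-hydroxyphenoxy]benzoate, via aryl formate 7 (not isolated)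
Conditions: mCPBA (1.5 equiv), CH2Cl2, 0 to 25 °C; NaHCO3 wash, solvent exchange; then K2CO3 (0.3 equiv), MeOH, 25 °C
Reagents that add atoms: 3-chloroperoxybenzoic acid (mCPBA), O=C(OO)c1cccc(Cl)c1
Why: Baeyer–Villiger (Dakin-type) oxidation: the trioxygenated aryl group migrates in the Criegee adduct in preference to hydride and gives formate 7, which mild methanolysis cleaves; the methyl benzoate is unchanged in methanol.

Step 6
Reactants: 8 methyl 4-[2,6-bis(benzyloxy)-4-hydroxyphenoxy]benzoate
Product: 9 methyl 4-[2,6-bis(benzyloxy)-4-hydroxy-3-iodophenoxy]benzoate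
Conditions: N-iodosuccinimide (1.0 equiv), MeCN, −20 to 0 °C
Reagents that add atoms: N-iodosuccinimide, O=C1CCC(=O)N1I
Why: Electrophilic aromatic iodination at one of the two equivalent positions ortho to the free hydroxyl; the para position is blocked, and one equivalent of reagent at low temperature limits double iodination.

Step 7
Reactants: 9 methyl 4-[2,6-bis(benzyloxy)-4-hydroxy-3-iodophenoxy]benzoate; 10 1-(benzyloxy)-4-ethynylbenzene
Product: 12 methyl 4-{[5,7-bis(benzyloxy)-2-(4-benzyloxyphenyl)-4-oxo-4H-chromen-6-yl]oxy}benzoate, via alkynyl ketone 11 (not isolated)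
Conditions: PdCl2(dppf) (5 mol %), CO (5 atm), Et2NH, DMF, 90 °C
Reagents that add atoms: carbon monoxide, [C-]#[O+]
Why: Carbonylative Sonogashira annulation of an ortho-iodophenol, a known flavone synthesis: oxidative addition, CO insertion and alkynylation give alkynyl ketone 11, and the secondary amine promotes 6-endo addition of the phenol oxygen to the β-carbon to close ring C of flavone 2. CO pressure suppresses the direct coupling that would lead to a benzofuran.

Step 8
Reactants: 13 4-methoxy-6-methyl-2H-pyran-2-one; 14 N-methoxy-N-methylacetamide
Product: 15 4-methoxy-6-(2-oxopropyl)-2H-pyran-2-one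
Conditions: LiN(iPr)2 (1.1 equiv), THF, −78 °C; then 14 (1.2 equiv), −78 to −40 °C; aq. NH4Cl
Reagents that add atoms: none
Why: Kinetic deprotonation of the vinylogous 6-methyl group and acylation of the lithiated pyranone by a Weinreb amide; the chelated tetrahedral adduct persists until the quench, so the more acidic product never meets the carbanion and one equivalent of base suffices.

Step 9
Reactants: 15 4-methoxy-6-(2-oxopropyl)-2H-pyran-2-one; 12 methyl 4-{[5,7-bis(benzyloxy)-2-(4-benzyloxyphenyl)-4-oxo-4H-chromen-6-yl]oxy}benzoate
Product: 16 6-[4-(4-{[5,7-bis(benzyloxy)-2-(4-benzyloxyphenyl)-4-oxo-4H-chromen-6-yl]oxy}phenyl)-2,4-dioxobutyl]-4-methoxy-2H-pyran-2-one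
Conditions: 15 (2.5 equiv), LiN(iPr)2 (5.2 equiv), THF, −78 to −30 °C; then 12 (1 equiv), −78 to 0 °C; AcOH
Reagents that add atoms: none
Why: Terminal acylation of a 1,3-dicarbonyl-type dianion by an ester: the first deprotonation occurs at the doubly activated methylene, the second at the methyl group, and only this more basic terminal carbanion attacks the methyl benzoate. The excess dianion also deprotonates the more acidic product, which protects it from further reaction.

Step 10
Reactants: 16 6-[4-(4-{[5,7-bis(benzyloxy)-2-(4-benzyloxyphenyl)-4-oxo-4H-chromen-6-yl]oxy}phenyl)-2,4-dioxobutyl]-4-methoxy-2H-pyran-2-one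
Product: 18 1-(2,6-dihydroxy-4-methoxyphenyl)-3-(4-{[5,7-bis(benzyloxy)-2-(4-benzyloxyphenyl)-4-oxo-4H-chromen-6-yl]oxy}phenyl)propane-1,3-dione, via ring-opened methyl ester 17 (not isolated)
Conditions: Mg(OMe)2 (10 equiv), MeOH–THF, 65 °C; then cold 1 M HCl
Reagents that add atoms: none
Why: Methoxide from Mg(OMe)2 adds to the lactone carbonyl of the 4-methoxy-2-pyranone and opens it to the (2E)-3-methoxy enoate 17, whose fixed double-bond geometry keeps the new methyl ester on the same side as the chain while the three ketones are held as a magnesium-chelated polyenolate. The carbon between the former pyranone C6 ketone and the next ketone (the future C4a) attacks the ester carbonyl, methoxide leaves, and enolization of the cyclic product gives aromatic ring A1. The closest known reaction type is the biomimetic Claisen cyclization of 3,5,7-triketo esters and of 6-(2,4-dioxoalkyl)-4-methoxy-2-pyranones to acylphloroglucinols with Mg(OMe)2, of which the 4-phenyl-2,4-dioxobutyl pyranone is the direct model. Ring A1 closes in a 6-exo-trig mode (enolate carbon onto an ester carbonyl outside the new ring), forming the C4a–C5 bond; no stereocentre is created. The step needs Claisen folding to win over aldol folding and over cleavage of the 1,3-diketone. Chelation keeps every ketone carbon enolized and non-electrophilic, so the ester is the only acceptor, and the wanted carbanion is the only one that can reach it through a six-membered transition state. The enol methyl ether of the pyranone is carried unchanged to C7, between two equivalent hydroxyls, so the position of the single methyl ether is not a matter of selectivity. Any reversible opening of ring C of flavone 2 by methoxide is repaired by the acid of step 11.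

Step 11
Reactants: 18 1-(2,6-dihydroxy-4-methoxyphenyl)-3-(4-{[5,7-bis(benzyloxy)-2-(4-benzyloxyphenyl)-4-oxo-4H-chromen-6-yl]oxy}phenyl)propane-1,3-dione
Product: 19 5,7-bis(benzyloxy)-2-(4-benzyloxyphenyl)-6-[4-(5-hydroxy-7-methoxy-4-oxo-4H-chromen-2-yl)phenoxy]-4H-chromen-4-one
Conditions: TsOH·H2O (0.2 equiv), toluene, 90 °C
Reagents that add atoms: none
Why: Acid-catalysed cyclodehydration of an ortho-hydroxyaryl 1,3-diketone, the last stage of the Baker–Venkataraman flavone synthesis; the two phenols are equivalent, so only one chromone can form, with the chelated 5-hydroxyl and the 7-methoxyl in place.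

Step 12
Reactants: 19 5,7-bis(benzyloxy)-2-(4-benzyloxyphenyl)-6-[4-(5-hydroxy-7-methoxy-4-oxo-4H-chromen-2-yl)phenoxy]-4H-chromen-4-one
Product: 20 neocryptomerin, 5,7-dihydroxy-6-[4-(5-hydroxy-7-methoxy-4-oxo-4H-chromen-2-yl)phenoxy]-2-(4-hydroxyphenyl)-4H-chromen-4-one
Conditions: BCl3 (10 equiv), pentamethylbenzene (10 equiv), CH2Cl2, −78 to −30 °C; then MeOH, water
Reagents that add atoms: none
Why: Lewis-acid debenzylation with BCl3, with pentamethylbenzene as a non-basic benzyl cation scavenger; at low temperature the non-chelated aryl methyl ether, the diaryl ether and both chromones are inert.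

## Compound list

1 | 3,4,5-trihydroxybenzaldehyde | O=Cc1cc(O)c(O)c(O)c1 | starting material
2 | 3,5-dihydroxy-4-(prop-2-en-1-yloxy)benzaldehyde | C=CCOc1c(O)cc(C=O)cc1O | intermediate
3 | 3,5-bis(benzyloxy)-4-(prop-2-en-1-yloxy)benzaldehyde | C=CCOc1c(OCc2ccccc2)cc(C=O)cc1OCc1ccccc1 | intermediate
4 | 3,5-bis(benzyloxy)-4-hydroxybenzaldehyde | O=Cc1cc(OCc2ccccc2)c(O)c(OCc2ccccc2)c1 | intermediate
5 | methyl 4-fluorobenzoate | COC(=O)c1ccc(F)cc1 | starting material
6 | methyl 4-[2,6-bis(benzyloxy)-4-formylphenoxy]benzoate | COC(=O)c1ccc(Oc2c(OCc3ccccc3)cc(C=O)cc2OCc2ccccc2)cc1 | intermediate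
7 | methyl 4-[2,6-bis(benzyloxy)-4-(formyloxy)phenoxy]benzoate (aryl formate, not isolated) | COC(=O)c1ccc(Oc2c(OCc3ccccc3)cc(OC=O)cc2OCc2ccccc2)cc1 | intermediate
8 | methyl 4-[2,6-bis(benzyloxy)-4-hydroxyphenoxy]benzoate | COC(=O)c1ccc(Oc2c(OCc3ccccc3)cc(O)cc2OCc2ccccc2)cc1 | intermediate
9 | methyl 4-[2,6-bis(benzyloxy)-4-hydroxy-3-iodophenoxy]benzoate | COC(=O)c1ccc(Oc2c(OCc3ccccc3)cc(O)c(I)c2OCc2ccccc2)cc1 | intermediate
10 | 1-(benzyloxy)-4-ethynylbenzene | C#Cc1ccc(OCc2ccccc2)cc1 | starting material
11 | methyl 4-{2,6-bis(benzyloxy)-3-[3-(4-benzyloxyphenyl)prop-2-ynoyl]-4-hydroxyphenoxy}benzoate (alkynyl ketone, not isolated) | COC(=O)c1ccc(Oc2c(OCc3ccccc3)cc(O)c(C(=O)C#Cc3ccc(OCc4ccccc4)cc3)c2OCc2ccccc2)cc1 | intermediate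
12 | methyl 4-{[5,7-bis(benzyloxy)-2-(4-benzyloxyphenyl)-4-oxo-4H-chromen-6-yl]oxy}benzoate | COC(=O)c1ccc(Oc2c(OCc3ccccc3)cc3oc(-c4ccc(OCc5ccccc5)cc4)cc(=O)c3c2OCc2ccccc2)cc1 | intermediate
13 | 4-methoxy-6-methyl-2H-pyran-2-one | COC1=CC(=O)OC(C)=C1 | starting material
14 | N-methoxy-N-methylacetamide | CON(C)C(C)=O | starting material
15 | 4-methoxy-6-(2-oxopropyl)-2H-pyran-2-one | COC1=CC(=O)OC(CC(C)=O)=C1 | intermediate
16 | 6-[4-(4-{[5,7-bis(benzyloxy)-2-(4-benzyloxyphenyl)-4-oxo-4H-chromen-6-yl]oxy}phenyl)-2,4-dioxobutyl]-4-methoxy-2H-pyran-2-one | COC1=CC(=O)OC(CC(=O)CC(=O)c2ccc(Oc3c(OCc4ccccc4)cc4oc(-c5ccc(OCc6ccccc6)cc5)cc(=O)c4c3OCc3ccccc3)cc2)=C1 | intermediate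
17 | methyl (2E)-9-(4-{[5,7-bis(benzyloxy)-2-(4-benzyloxyphenyl)-4-oxo-4H-chromen-6-yl]oxy}phenyl)-3-methoxy-5,7,9-trioxonon-2-enoate (ring-opened ester, not isolated) | COC(=O)/C=C(OC)\CC(=O)CC(=O)CC(=O)c1ccc(Oc2c(OCc3ccccc3)cc3oc(-c4ccc(OCc5ccccc5)cc4)cc(=O)c3c2OCc2ccccc2)cc1 | intermediate
18 | 1-(2,6-dihydroxy-4-methoxyphenyl)-3-(4-{[5,7-bis(benzyloxy)-2-(4-benzyloxyphenyl)-4-oxo-4H-chromen-6-yl]oxy}phenyl)propane-1,3-dione | COc1cc(O)c(C(=O)CC(=O)c2ccc(Oc3c(OCc4ccccc4)cc4oc(-c5ccc(OCc6ccccc6)cc5)cc(=O)c4c3OCc3ccccc3)cc2)c(O)c1 | intermediate
19 | 5,7-bis(benzyloxy)-2-(4-benzyloxyphenyl)-6-[4-(5-hydroxy-7-methoxy-4-oxo-4H-chromen-2-yl)phenoxy]-4H-chromen-4-one | COc1cc(O)c2c(=O)cc(-c3ccc(Oc4c(OCc5ccccc5)cc5oc(-c6ccc(OCc7ccccc7)cc6)cc(=O)c5c4OCc4ccccc4)cc3)oc2c1 | intermediate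
20 | neocryptomerin, 5,7-dihydroxy-6-[4-(5-hydroxy-7-methoxy-4-oxo-4H-chromen-2-yl)phenoxy]-2-(4-hydroxyphenyl)-4H-chromen-4-one | COc1cc(O)c2c(=O)cc(-c3ccc(Oc4c(O)cc5oc(-c6ccc(O)cc6)cc(=O)c5c4O)cc3)oc2c1 | target

## Step count and risks

Total step count: 12. Longest linear sequence: 11 steps (steps 1 to 7 and 9 to 12, from 1 to 20); the pyranone arm adds one step (step 8) and joins at step 9.

**Step 10 (key step).** The chain may fold by aldol condensation (the carbon between the enol ether and the new ketone attacking the aryl ketone) if chelation is incomplete. Methoxide may also cleave the aroyl–methylene bond by retro-Claisen reaction, or open ring C of flavone 2 and give mixtures. The fallback gives up the ring construction and makes the same diketone by acyl transfer onto a ready-made ring. It sets out from 12. Hydrolysis with LiOH in THF–water would give 4-{[5,7-bis(benzyloxy)-2-(4-benzyloxyphenyl)-4-oxo-4H-chromen-6-yl]oxy}benzoic acid F1. Carbodiimide esterification with one hydroxyl of commercial 2,6-dihydroxy-4-methoxyacetophenone would give 2-acetyl-3-hydroxy-5-methoxyphenyl 4-{[5,7-bis(benzyloxy)-2-(4-benzyloxyphenyl)-4-oxo-4H-chromen-6-yl]oxy}benzoate F2. Baker–Venkataraman rearrangement with LiN(SiMe3)2 in THF would transfer the aroyl group to the acetyl carbon and rejoin the route at 18.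

**Step 9.** Acylation of the dianion by a methyl ester may be slow at low temperature. Proton transfer from product to dianion could then stall the reaction, the carbanion could add to the chromone of 12, or the dianion could self-condense on warming. The fallback changes the acyl donor to one that reacts at −78 °C through a stable chelated adduct. It sets out from 12. Treatment with N,O-dimethylhydroxylamine hydrochloride and AlMe3 would give 4-{[5,7-bis(benzyloxy)-2-(4-benzyloxyphenyl)-4-oxo-4H-chromen-6-yl]oxy}-N-methoxy-N-methylbenzamide F3. Its reaction with the dianion of 15 would rejoin the route at 16.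

**Step 7.** Direct coupling without CO insertion would lead to a 2-arylbenzofuran. 5-exo closure would give an aurone. Oxidative addition at the doubly ortho-substituted iodide may be slow, and diethylamine may slowly attack the methyl ester. The fallback builds ring C of flavone 2 by the chalcone route without Lewis acid or hydroxide. It sets out from 9. Stille coupling with tributyl(1-ethoxyvinyl)stannane (Pd(PPh3)4, toluene, 100 °C) would give methyl 4-[2,6-bis(benzyloxy)-3-(1-ethoxyethenyl)-4-hydroxyphenoxy]benzoate F4. Dilute HCl would hydrolyse it to methyl 4-[3-acetyl-2,6-bis(benzyloxy)-4-hydroxyphenoxy]benzoate F5. Claisen–Schmidt condensation with 4-(benzyloxy)benzaldehyde under NaOMe in dry methanol, which cannot change a methyl ester, would give methyl 4-{2,6-bis(benzyloxy)-3-[(2E)-3-(4-benzyloxyphenyl)prop-2-enoyl]-4-hydroxyphenoxy}benzoate F6. Oxidative cyclization with catalytic I2 in DMSO at 120 °C would rejoin the route at 12.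

**Step 4.** The phenoxide of 4 is weakly nucleophilic (para-formyl) and flanked by two benzyloxy groups, and the fluoride is only moderately activated. Substitution may therefore be slow, and ester cleavage by carbonate and adventitious water may compete at the temperature needed. The fallback replaces the addition–elimination by a copper-catalysed Ullmann ether synthesis. It sets out from 4. Coupling with methyl 4-iodobenzoate (CuI, picolinic acid, K3PO4, DMSO, 90 °C), conditions suited to hindered phenols, would rejoin the route at 6 with no new intermediate.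

## Further compounds

F1 | step 10 | 4-{[5,7-bis(benzyloxy)-2-(4-benzyloxyphenyl)-4-oxo-4H-chromen-6-yl]oxy}benzoic acid | O=C(O)c1ccc(Oc2c(OCc3ccccc3)cc3oc(-c4ccc(OCc5ccccc5)cc4)cc(=O)c3c2OCc2ccccc2)cc1
F2 | step 10 | 2-acetyl-3-hydroxy-5-methoxyphenyl 4-{[5,7-bis(benzyloxy)-2-(4-benzyloxyphenyl)-4-oxo-4H-chromen-6-yl]oxy}benzoate | COc1cc(O)c(C(C)=O)c(OC(=O)c2ccc(Oc3c(OCc4ccccc4)cc4oc(-c5ccc(OCc6ccccc6)cc5)cc(=O)c4c3OCc3ccccc3)cc2)c1
F3 | step 9 | 4-{[5,7-bis(benzyloxy)-2-(4-benzyloxyphenyl)-4-oxo-4H-chromen-6-yl]oxy}-N-methoxy-N-methylbenzamide | CON(C)C(=O)c1ccc(Oc2c(OCc3ccccc3)cc3oc(-c4ccc(OCc5ccccc5)cc4)cc(=O)c3c2OCc2ccccc2)cc1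
F4 | step 7 | methyl 4-[2,6-bis(benzyloxy)-3-(1-ethoxyethenyl)-4-hydroxyphenoxy]benzoate | CCOC(=C)c1c(O)cc(OCc2ccccc2)c(Oc2ccc(C(=O)OC)cc2)c1OCc1ccccc1
F5 | step 7 | methyl 4-[3-acetyl-2,6-bis(benzyloxy)-4-hydroxyphenoxy]benzoate | CC(=O)c1c(O)cc(OCc2ccccc2)c(Oc2ccc(C(=O)OC)cc2)c1OCc1ccccc1
F6 | step 7 | methyl 4-{2,6-bis(benzyloxy)-3-[(2E)-3-(4-benzyloxyphenyl)prop-2-enoyl]-4-hydroxyphenoxy}benzoate | COC(=O)c1ccc(Oc2c(OCc3ccccc3)cc(O)c(C(=O)/C=C/c3ccc(OCc4ccccc4)cc3)c2OCc2ccccc2)cc1
F0 | step 4 | none | none
A1 | alternative 1 | methyl 4-[2-(benzyloxy)-6-hydroxy-4-(triisopropylsilyloxy)phenoxy]benzoate | COC(=O)c1ccc(Oc2c(O)cc(O[Si](C(C)C)(C(C)C)C(C)C)cc2OCc2ccccc2)cc1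
A2 | alternative 1 | methyl 4-{[2-(benzyloxy)-4-oxocyclobut-2-en-1-yl]oxy}benzoate (racemic) | O=C1C=C(OCc2ccccc2)C1Oc1ccc(C(=O)OC)cc1
A3 | alternative 1 | (ethynyloxy)tri(propan-2-yl)silane | C#CO[Si](C(C)C)(C(C)C)C(C)C
A4 | alternative 2 | methyl 4-{[5,7-diisopropoxy-2-(4-isopropoxyphenyl)-4-oxo-4H-chromen-6-yl]oxy}benzoate | COC(=O)c1ccc(Oc2c(OC(C)C)cc3oc(-c4ccc(OC(C)C)cc4)cc(=O)c3c2OC(C)C)cc1
A5 | alternative 2 | methyl 4-[4-hydroxy-2,6-di(propan-2-yloxy)phenoxy]benzoate | COC(=O)c1ccc(Oc2c(OC(C)C)cc(O)cc2OC(C)C)cc1
A6 | alternative 2 | ethyl 3-oxo-3-[4-(propan-2-yloxy)phenyl]propanoate | CCOC(=O)CC(=O)c1ccc(OC(C)C)cc1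
A7 | alternative 3 | methyl 4-[2,6-bis(benzyloxy)-4-(tert-butyldimethylsilyloxy)phenoxy]benzoate | COC(=O)c1ccc(Oc2c(OCc3ccccc3)cc(O[Si](C)(C)C(C)(C)C)cc2OCc2ccccc2)cc1
A8 | alternative 3 | methyl 2-oxo-2H-pyran-5-carboxylate (methyl coumalate) | COC(=O)C1=COC(=O)C=C1
A9 | alternative 3 | [3,5-bis(benzyloxy)-4-(ethynyloxy)phenoxy](tert-butyl)dimethylsilane | C#COc1c(OCc2ccccc2)cc(O[Si](C)(C)C(C)(C)C)cc1OCc1ccccc1
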